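The route disconnects the C1–C2 bond of the cyclohexene (C1 OAc, C2 OH, C3 OH, C4=C5 bearing C7H2OBz, C6 OBz). Because the C1/C2 diol is cis and lies trans to both neighbouring oxygens at C6 and C3, and because C3–C4=C5–C6 is a Z-alkene with cis-1,4 oxygens, one SmI2 pinacol cyclisation of an acyclic (Z)-1,6-dialdehyde should close the ring, form C1–C2 and set both carbinol centres. The dialdehyde carries a 2-naphthylmethyl ether at C3, a TBS ether at C6 and a TBDPS ether at C7. It comes from levoglucosenone, whose pyranose ring fixes the alkene geometry and the C6 configuration.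

Key step: step 13

Remarks:
- Ring atoms are numbered as above. Intermediates 3–15 use carbohydrate numbering (sugar C1–C6, C7 = added carbon); sugar C1, C2, C3, C4, C5, C6 become ring atoms C2, C3, C4, C5, C6, C1.
- NAP = 2-naphthylmethyl.
- Assumption: 10 and 11 are anomeric mixtures and 17–20 are epimeric at the orthoester carbon. These centres are lost later and are left undefined in the SMILES.

Step 1
Reactants: 1 levoglucosenone; 2 methanol
Product: 3 4-C-(hydroxymethyl) ketone (hydroxymethyl on sugar C4, on the face opposite the anhydro bridge)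
Conditions: MeOH (solvent), Ph2CO (0.3 equiv), hν (350 nm), Ar, rt
Reagents that add atoms: none
Why: Benzophenone-sensitised photochemical radical conjugate addition (Giese-type hydroxymethylation), a known reaction of carbohydrate enones, should deliver the nucleophilic hydroxymethyl radical to the β-carbon (sugar C4) from the face opposite the anhydro bridge, a centre that is flattened again in step 3.

Step 2
Reactants: 3 4-C-(hydroxymethyl) ketone
Product: 4 TBDPS ether of the ketone
Conditions: TBDPSCl, imidazole, DMF, 0 °C → rt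
Reagents that add atoms: tert-butyl(chloro)diphenylsilane, CC(C)(C)[Si](Cl)(c1ccccc1)c1ccccc1
Why: Imidazole-promoted silylation of the primary alcohol should install a silyl ether that is robust enough for the acidic steps 8 and 11 and is still removed by fluoride together with the TBS group in step 15.

Step 3
Reactants: 4 TBDPS ether of the ketone
Product: 5 4-C-[(tert-butyldiphenylsilyloxy)methyl]levoglucosenone (enone)
Conditions: IBX (2.2 equiv), DMSO/PhF (1:2), 70 °C
Reagents that add atoms: none
Why: IBX-mediated α,β-dehydrogenation of a ketone should restore the enone, because the carbonyl can enolise only toward C3 (C1 is a bridgehead acetal carbon), so that the C3=C4 double bond now carrying the C7 arm is the only possible outcome.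

Step 4
Reactants: 5 enone
Product: 6 threo allylic alcohol (C2 hydroxyl on the bridge face, 2S)
Conditions: NaBH4, CeCl3·7H2O, MeOH, −40 → 0 °C
Reagents that add atoms: none
Why: Luche 1,2-reduction should deliver hydride to the carbonyl face opposite the anhydro bridge, which sets sugar C2 as S (threo), the usual outcome for levoglucosenone-type ketones.

Step 5
Reactants: 6 threo allylic alcohol
Product: 7 erythro 4-nitrobenzoate (2R)
Conditions: 4-O2NC6H4CO2H, PPh3, DIAD, THF, 0 °C → rt
Reagents that add atoms: 4-nitrobenzoic acid, OC(=O)c1ccc(cc1)[N+](=O)[O-]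
Why: Mitsunobu esterification proceeds by SN2 displacement of the oxyphosphonium group at the allylic C2 and should invert it to the 2R (erythro) configuration that ring atom C3 of the target requires.

Step 6
Reactants: 7 erythro 4-nitrobenzoate
Product: 8 erythro allylic alcohol (C2 hydroxyl on the face opposite the bridge, 2R)
Conditions: K2CO3 (0.3 equiv), MeOH, 0 °C → rt
Reagents that add atoms: none
Why: Carbonate-catalysed transesterification (methanolysis) of the electron-poor aryl ester should free the 2R alcohol without touching the silyl ether or the bicyclic acetal.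

Step 7
Reactants: 8 erythro allylic alcohol
Product: 9 2-O-NAP ether
Conditions: NaH, 2-(bromomethyl)naphthalene, Bu4NI (cat.), THF/DMF, 0 °C → rt
Reagents that add atoms: 2-(bromomethyl)naphthalene, BrCc1ccc2ccccc2c1
Why: Williamson etherification should give the NAP ether, chosen because it tolerates the Lewis acid of step 8 better than a 4-methoxybenzyl ether, has no carbonyl that SmI2 could cleave next to the future aldehyde, and is removed oxidatively at the end.

Step 8
Reactants: 9 2-O-NAP ether
Product: 10 1,6-di-O-acetyl pyranose (anomeric mixture)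
Conditions: Ac2O, TESOTf (0.1 equiv), CH2Cl2, −20 → 0 °C; Et3N quench
Reagents that add atoms: acetic anhydride, CC(=O)OC(C)=O
Why: Lewis-acid-catalysed acetolysis of the 1,6-anhydro bridge (acylation of O6, C1–O6 cleavage to the pyranosyl oxocarbenium ion, capture by acetate) should open the bicycle irreversibly, whereas aqueous hydrolysis is an equilibrium, and it leaves C2 and C5 untouched.

Step 9
Reactants: 10 1,6-di-O-acetyl pyranose
Product: 12 (2R,3Z,5S)-hex-3-ene-1,5,6-triol bearing 2-O-NAP and 4-CH2OTBDPS, via pyranose hemiacetal 11 (not isolated)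
Conditions: NaBH4, K2CO3 (cat.), MeOH/THF, 0 °C → rt
Reagents that add atoms: none
Why: Transesterification of the two acetates releases the hemiacetal, whose open-chain aldehyde is reduced at once by borohydride (reduction of an aldose to its alditol), which should give the acyclic triol with the Z geometry inherited from the pyranose ring and without time for enolisation at C2.

Step 10
Reactants: 12 triol
Product: 13 1,5,6-tris-TBS ether
Conditions: TBSOTf (3.6 equiv), 2,6-lutidine, CH2Cl2, −78 → 0 °C
Reagents that add atoms: tert-butyldimethylsilyl trifluoromethanesulfonate, CC(C)(C)[Si](C)(C)OS(=O)(=O)C(F)(F)F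
Why: Exhaustive silylation with the silyl triflate and a hindered pyridine base should cap both primary hydroxyls and the hindered allylic C5 hydroxyl.

Step 11
Reactants: 13 tris-TBS ether
Product: 14 1,6-diol (C5 OTBS, C7 OTBDPS, C2 ONAP retained)
Conditions: CSA (0.1 equiv), MeOH/CH2Cl2 (1:1), 0 °C; Et3N quench
Reagents that add atoms: none
Why: Acid-catalysed methanolysis of silyl ethers is governed by steric access, so the two primary TBS ethers should be cleaved well before the secondary allylic TBS ether and the far more acid-stable primary TBDPS ether.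

Step 12
Reactants: 14 1,6-diol
Product: 15 (2R,3Z,5S)-dialdehyde
Conditions: (COCl)2, DMSO, CH2Cl2, −78 °C; iPr2NEt, −78 → −40 °C; cold pH 7 buffer; crude used at once
Reagents that add atoms: none
Why: Swern oxidation of both primary alcohols under cold non-aqueous conditions with a hindered amine should give the dialdehyde without over-oxidation, and the crude product is carried on at once because α-alkoxy β,γ-unsaturated aldehydes epimerise and conjugate easily.

Step 13
Reactants: 15 (2R,3Z,5S)-dialdehyde
Product: 16 cyclohexene cis-1,2-diol (C1 and C2 hydroxyls cis, both trans to O3 and O6)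
Conditions: SmI2 (3 equiv, 0.1 M in THF), t-BuOH (3 equiv), THF (0.01 M), −78 → −20 °C; aq. NH4Cl
Reagents that add atoms: none
Why: Each aldehyde accepts one electron from divalent samarium to give a ketyl, and the oxophilic samarium centres hold the two ketyl oxygens together while the carbon–carbon bond forms, so that a cyclic samarium diolate results and is protonated on work-up. The closest known reaction type is the SmI2 pinacol cyclisation of carbohydrate-derived 1,6-dialdehydes to cis-cyclohexane-1,2-diols used in cyclitol synthesis. The ring closes in a 6-exo-trig mode, the ketyl carbon C2 attacking the carbonyl carbon C1 whose oxygen stays outside the ring. The cis relation of the new C1 and C2 carbinols comes from the samarium bridge between the two oxygens, and their orientation trans to O6 and O3 comes from each new C–O bond avoiding the dipole and bulk of the adjacent ether. The step needs one cis-diol out of four possible diastereomers; because the C3 and C6 oxygens sit on the same ring face, both directing effects point to the same face, and the Z alkene holds the two carbonyls close enough for coupling to outrun simple reduction, α-alkoxy elimination and oligomerisation. Low temperature, dilution and immediate use of the crude dialdehyde guard against enolisation of the β,γ-unsaturated aldehydes.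

Step 14
Reactants: 16 cyclohexene cis-1,2-diol
Product: 17 cyclic methyl orthoacetate across O1/O2
Conditions: MeC(OMe)3, PPTS (cat.), CH2Cl2, rt; Et3N quench
Reagents that add atoms: trimethyl orthoacetate, CC(OC)(OC)OC
Why: Acid-catalysed orthoester exchange with the cis-1,2-diol should form the five-membered cyclic orthoacetate, which is stable to the fluoride and acylation steps that follow and already holds the acetyl carbon intended for O1.

Step 15
Reactants: 17 cyclic orthoacetate
Product: 18 orthoester 6,7-diol
Conditions: TBAF, THF, 0 °C → rt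
Reagents that add atoms: none
Why: Fluoride-mediated desilylation should remove both the TBS and the TBDPS ether, whereas the orthoester and the NAP ether are inert to basic fluoride.

Step 16
Reactants: 18 orthoester 6,7-diol
Product: 19 orthoester 6,7-dibenzoate
Conditions: Bz2O, Et3N, DMAP (cat.), CH2Cl2, 0 °C → rt
Reagents that add atoms: benzoic anhydride, O=C(OC(=O)c1ccccc1)c1ccccc1
Why: DMAP-catalysed acylation with the anhydride should benzoylate the primary C7 and the secondary C6 hydroxyl under basic conditions that generate no HCl and so spare the orthoester.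

Step 17
Reactants: 19 orthoester 6,7-dibenzoate
Product: 20 3-hydroxy orthoester dibenzoate
Conditions: DDQ, CH2Cl2/pH 7 phosphate buffer (10:1), 0 °C → rt
Reagents that add atoms: none
Why: Oxidative cleavage of the NAP ether by DDQ (benzylic hydride abstraction and hydrolysis of the oxocarbenium ion) in buffered two-phase medium should free the C3 hydroxyl, and it is done while O2 is still tied up so that no neighbouring hydroxyl can trap the cation as an acetal.

Step 18
Reactants: 20 3-hydroxy orthoester dibenzoate
Product: 21 target CNP0213675.1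
Conditions: AcOH/H2O (4:1), rt
Reagents that add atoms: water, O
Why: Mild acid hydrolysis of a cyclic orthoester passes through a dioxolan-2-ylium ion and a hemiorthoester that collapses to the axial ester and the equatorial alcohol, and since allylic 1,2-strain with the C5 side chain holds O6 pseudoaxial and therefore the trans-disposed O1 axial, the acetate should end on O1 and leave the C2 hydroxyl free.

Compound list
1 | levoglucosenone, (1S,5R)-6,8-dioxabicyclo[3.2.1]oct-2-en-4-one | O=C1C=C[C@H]2CO[C@@H]1O2 | starting material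
2 | methanol | CO | starting material
3 | 1,6-anhydro-3,4-dideoxy-4-C-(hydroxymethyl)-β-D-hexopyranos-2-ulose, CH2OH on C4 opposite the O6–C6 bridge; (1S,2R,5R)-2-(hydroxymethyl)-6,8-dioxabicyclo[3.2.1]octan-4-one | O=C1C[C@H](CO)[C@H]2CO[C@@H]1O2 | intermediate
4 | TBDPS ether of 3 (4-C-[(tert-butyldiphenylsilyloxy)methyl] ketone) | O=C1C[C@H](CO[Si](c3ccccc3)(c3ccccc3)C(C)(C)C)[C@H]2CO[C@@H]1O2 | intermediate
5 | 4-C-[(tert-butyldiphenylsilyloxy)methyl]levoglucosenone (C3=C4 enone) | O=C1C=C(CO[Si](c3ccccc3)(c3ccccc3)C(C)(C)C)[C@H]2CO[C@@H]1O2 | intermediate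
6 | 1,6-anhydro-3,4-dideoxy-4-C-[(tert-butyldiphenylsilyloxy)methyl]-β-D-threo-hex-3-enopyranose (2S, hydroxyl on the bridge face) | O[C@H]1C=C(CO[Si](c3ccccc3)(c3ccccc3)C(C)(C)C)[C@H]2CO[C@@H]1O2 | intermediate
7 | 2-O-(4-nitrobenzoyl) derivative of the D-erythro alcohol (2R) | O=C(O[C@@H]1C=C(CO[Si](c3ccccc3)(c3ccccc3)C(C)(C)C)[C@H]2CO[C@@H]1O2)c4ccc(cc4)[N+](=O)[O-] | intermediate
8 | 1,6-anhydro-3,4-dideoxy-4-C-[(tert-butyldiphenylsilyloxy)methyl]-β-D-erythro-hex-3-enopyranose (2R, hydroxyl opposite the bridge) | O[C@@H]1C=C(CO[Si](c3ccccc3)(c3ccccc3)C(C)(C)C)[C@H]2CO[C@@H]1O2 | intermediate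
9 | 2-O-(2-naphthylmethyl) ether of 8 | C(O[C@@H]1C=C(CO[Si](c3ccccc3)(c3ccccc3)C(C)(C)C)[C@H]2CO[C@@H]1O2)c4ccc5ccccc5c4 | intermediate
10 | 1,6-di-O-acetyl-3,4-dideoxy-2-O-(2-naphthylmethyl)-4-C-[(tert-butyldiphenylsilyloxy)methyl]-D-erythro-hex-3-enopyranose (anomeric mixture) | CC(=O)OC[C@H]1OC(OC(C)=O)[C@H](OCc2ccc3ccccc3c2)C=C1CO[Si](c1ccccc1)(c1ccccc1)C(C)(C)C | intermediate
11 | 3,4-dideoxy-2-O-(2-naphthylmethyl)-4-C-[(tert-butyldiphenylsilyloxy)methyl]-D-erythro-hex-3-enopyranose (free hemiacetal, anomeric mixture) | OC[C@H]1OC(O)[C@H](OCc2ccc3ccccc3c2)C=C1CO[Si](c1ccccc1)(c1ccccc1)C(C)(C)C | intermediate (not isolated)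
12 | (2R,3Z,5S)-4-[(tert-butyldiphenylsilyloxy)methyl]-2-(naphthalen-2-ylmethoxy)hex-3-ene-1,5,6-triol | OC[C@H](OCc1ccc2ccccc2c1)/C=C(CO[Si](c1ccccc1)(c1ccccc1)C(C)(C)C)\[C@H](O)CO | intermediate
13 | 1,5,6-tris-O-(tert-butyldimethylsilyl) ether of 12 | CC(C)(C)[Si](C)(C)OC[C@H](OCc1ccc2ccccc2c1)/C=C(CO[Si](c1ccccc1)(c1ccccc1)C(C)(C)C)\[C@H](O[Si](C)(C)C(C)(C)C)CO[Si](C)(C)C(C)(C)C | intermediate
14 | (2R,3Z,5S)-5-(tert-butyldimethylsilyloxy)-4-[(tert-butyldiphenylsilyloxy)methyl]-2-(naphthalen-2-ylmethoxy)hex-3-ene-1,6-diol | OC[C@H](OCc1ccc2ccccc2c1)/C=C(CO[Si](c1ccccc1)(c1ccccc1)C(C)(C)C)\[C@H](O[Si](C)(C)C(C)(C)C)CO | intermediate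
15 | (2R,3Z,5S)-5-(tert-butyldimethylsilyloxy)-4-[(tert-butyldiphenylsilyloxy)methyl]-2-(naphthalen-2-ylmethoxy)hex-3-enedial | O=C[C@H](OCc1ccc2ccccc2c1)/C=C(CO[Si](c1ccccc1)(c1ccccc1)C(C)(C)C)\[C@H](O[Si](C)(C)C(C)(C)C)C=O | intermediate
16 | (1S,2R,3R,6S)-6-(tert-butyldimethylsilyloxy)-5-[(tert-butyldiphenylsilyloxy)methyl]-3-(naphthalen-2-ylmethoxy)cyclohex-4-ene-1,2-diol (1,2-cis; O3 and O6 on the other face) | O[C@H]1[C@@H](O)[C@H](OCc2ccc3ccccc3c2)C=C(CO[Si](c2ccccc2)(c2ccccc2)C(C)(C)C)[C@@H]1O[Si](C)(C)C(C)(C)C | intermediate
17 | 1,2-O-(1-methoxyethylidene) derivative of 16 (2-methoxy-2-methyl-1,3-dioxolane cis-fused at C1/C2; epimers at the orthoester carbon) | COC1(C)O[C@H]2[C@@H](O1)[C@H](OCc3ccc4ccccc4c3)C=C(CO[Si](c3ccccc3)(c3ccccc3)C(C)(C)C)[C@@H]2O[Si](C)(C)C(C)(C)C | intermediate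
18 | orthoester 17 with free C6 and C7 hydroxyls | COC1(C)O[C@H]2[C@@H](O1)[C@H](OCc3ccc4ccccc4c3)C=C(CO)[C@@H]2O | intermediate
19 | 6,7-di-O-benzoate of 18 | COC1(C)O[C@H]2[C@@H](O1)[C@H](OCc3ccc4ccccc4c3)C=C(COC(=O)c3ccccc3)[C@@H]2OC(=O)c3ccccc3 | intermediate
20 | orthoester dibenzoate with free C3 hydroxyl | COC1(C)O[C@H]2[C@@H](O1)[C@H](O)C=C(COC(=O)c3ccccc3)[C@@H]2OC(=O)c3ccccc3 | intermediate
21 | (1S,2S,3R,6S)-6-(benzoyloxy)-5-[(benzoyloxy)methyl]-2,3-dihydroxycyclohex-4-en-1-yl acetate (CNP0213675.1) | CC(=O)O[C@H]1[C@@H](O)[C@H](O)C=C(COC(=O)c2ccccc2)[C@@H]1OC(=O)c1ccccc1 | target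

Total step count: 18
Longest linear sequence: 18 steps (1 → 21)

Steps most likely to fail

1. Step 13 (pinacol cyclisation). What may go wrong: incomplete facial control in the coupling, expulsion of an α-alkoxy group from a ketyl by reductive elimination, or enolisation that moves the double bond into conjugation before coupling. The fallback forms the same C1–C2 bond by metathesis and sets the diol afterwards. It sets out from dialdehyde 15, which is methylenated twice with Ph3P=CH2 (from Ph3PCH3Br and KN(SiMe3)2, THF, −78 °C) to the acyclic triene F1. Ring-closing metathesis with the second-generation Grubbs catalyst RuCl2(=CHPh)(PCy3)(H2IMes) in CH2Cl2 should close the cyclohexa-1,4-diene F2 with loss of ethene, the trisubstituted C4=C5 alkene being a spectator. Catalytic OsO4 with N-methylmorpholine N-oxide should then dihydroxylate the more accessible disubstituted C1=C2 bond from the face opposite both allylic ethers, and the route is rejoined at diol 16.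

2. Step 18 (orthoester opening). What may go wrong: delivery of the acetate to O2 instead of O1 if the ring reacts through the other half-chair, or acyl migration between the cis oxygens afterwards. The fallback uses acylation under stannylene control, which selects the equatorial oxygen and is therefore complementary to orthoester opening. It sets out from diol 16, which is protected as the silylated acetonide F3 (2,2-dimethoxypropane, PPTS). TBAF should give the acetonide diol F4, Bz2O/DMAP/Et3N the acetonide dibenzoate F5, and aqueous AcOH at 40 °C the cis-diol dibenzoate F6. Bu2SnO (toluene, reflux) followed by AcCl at 0 °C should acetylate one hydroxyl to the NAP-protected 1-acetate F7, and DDQ removes the NAP ether to arrive at target 21.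

3. Step 8 (acetolysis). What may go wrong: cleavage of the NAP or silyl ether by the Lewis acid, or intramolecular attack of the naphthalene ring on the oxocarbenium ion. The fallback is direct hydrolysis with water as the only nucleophile. It sets out from NAP ether 9, which is heated with 1 M aqueous HCl in dioxane at 50 °C to give hemiacetal 11 directly. After neutralisation NaBH4 is added to the same flask and the route is rejoined at triol 12; unchanged 9 is inert to borohydride and can be recycled. No compound outside the list is formed (F0).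

Further compounds
F1 | step 13 | (Z)-3-(naphthalen-2-ylmethoxy)-5-[(tert-butyldiphenylsilyloxy)methyl]-6-(tert-butyldimethylsilyloxy)octa-1,4,7-triene, configurations as in 15 | C=C[C@H](OCc1ccc2ccccc2c1)/C=C(CO[Si](c1ccccc1)(c1ccccc1)C(C)(C)C)\[C@H](O[Si](C)(C)C(C)(C)C)C=C
F2 | step 13 | 3-(naphthalen-2-ylmethoxy)-6-(tert-butyldimethylsilyloxy)-1-[(tert-butyldiphenylsilyloxy)methyl]cyclohexa-1,4-diene, O3 and O6 cis | C1=C[C@H](OCc2ccc3ccccc3c2)C=C(CO[Si](c2ccccc2)(c2ccccc2)C(C)(C)C)[C@@H]1O[Si](C)(C)C(C)(C)C
F3 | step 18 | 1,2-O-isopropylidene derivative of 16 | CC1(C)O[C@H]2[C@@H](O1)[C@H](OCc3ccc4ccccc4c3)C=C(CO[Si](c3ccccc3)(c3ccccc3)C(C)(C)C)[C@@H]2O[Si](C)(C)C(C)(C)C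
F4 | step 18 | acetonide with free C6 and C7 hydroxyls | CC1(C)O[C@H]2[C@@H](O1)[C@H](OCc3ccc4ccccc4c3)C=C(CO)[C@@H]2O
F5 | step 18 | acetonide 6,7-dibenzoate | CC1(C)O[C@H]2[C@@H](O1)[C@H](OCc3ccc4ccccc4c3)C=C(COC(=O)c3ccccc3)[C@@H]2OC(=O)c3ccccc3
F6 | step 18 | 6,7-di-O-benzoyl-3-O-(2-naphthylmethyl) cyclohexene cis-1,2-diol | O[C@H]1[C@@H](O)[C@H](OCc2ccc3ccccc3c2)C=C(COC(=O)c2ccccc2)[C@@H]1OC(=O)c2ccccc2
F7 | step 18 | 1-O-acetyl-6,7-di-O-benzoyl-3-O-(2-naphthylmethyl) derivative with free C2 hydroxyl | CC(=O)O[C@H]1[C@@H](O)[C@H](OCc2ccc3ccccc3c2)C=C(COC(=O)c2ccccc2)[C@@H]1OC(=O)c2ccccc2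
F0 | step 8 | none | none
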